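Numbering: C1 is the alkene carbon bearing C7H2OBz, C2 the alkene CH, C3–C6 the carbinol carbons (benzoate on O5). The route exploits the cis relationship of O3 and O6 on the two ring carbons that flank the C1=C2 unit of the cyclohexene: C3–C6 is an (E,E)-1,4-diacyloxybutadiene and C7–C1–C2 a 2-bromoacrolein. One catalytic enantioselective Diels–Alder reaction between the purchased symmetrical diene diacetate and 2-bromoacrolein (one step from acrolein) forms C2–C3 and C1–C6, closes the carbocycle and fixes C3 and C6. Dihydroxylation anti to the acetates, orthobenzoate masking, loss of HBr (bromine placing the alkene at C1=C2), reduction, benzoylation and acidic unmasking complete the synthesis.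

Key step: step 2

Assumption: the cycloaddition is taken to run formyl-endo (usual for 2-substituted acroleins with acyclic 1-oxygenated dienes) on the C1 Re face that the (S)-catalyst is predicted to expose; the formyl-exo adduct from the same catalyst is antipodal at C3/C6, so it is removed by chromatography, and the (R)-catalyst is used instead if the sense of induction proves reversed.

Face convention used below: β is the ring face bearing O3 and O6, α the face bearing O4 and O5. Atom labels C1–C7 follow the target numbering throughout.

Step 1
Reactants: 1 acrolein
Product: 3 2-bromoacrolein, via 2,3-dibromopropanal 2 (not isolated)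
Conditions: Br2, CH2Cl2, −78 °C; then Et3N, −78 → 0 °C; distilled and used fresh
Reagents that add atoms: bromine, BrBr
Why: Electrophilic bromine addition to the alkene gives the vicinal dibromide, whose acidic α-hydrogen lets triethylamine expel the β-bromide (E1cB dehydrobromination), the standard preparation of this dienophile.

Step 2
Reactants: 3 2-bromoacrolein; 4 (1E,3E)-buta-1,3-diene-1,4-diyl diacetate
Product: 5 (1R,2R,5R)-2,5-diacetoxy-1-bromocyclohex-3-ene-1-carbaldehyde (formyl cis to both acetoxy groups, bromine trans)
Conditions: (S)-3,3-diphenyl-1-(o-tolyl)tetrahydro-1H,3H-pyrrolo[1,2-c][1,3,2]oxazaborole (20 mol %), HN(SO2CF3)2 (17 mol %), CH2Cl2, −78 → −20 °C; chromatographic removal of the exo adduct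
Reagents that add atoms: none
Why: The N-protonated oxazaborolidine binds the formyl oxygen of 3 (B–O coordination reinforced by a formyl C–H···O contact), lowers its LUMO and stacks the s-trans enal on a phenyl group, so the s-cis diene should add to the exposed C1 Re face in a concerted, asynchronous, suprafacial [4+2] cycloaddition. The closest known reaction type is the oxazaborolidinium-catalysed Diels–Alder reaction of 2-bromoacrolein with butadienes and cyclopentadiene, together with the thermal cycloaddition of 4 with acrylic dienophiles. The six-membered carbocycle is closed by intermolecular [4+2] annulation, both σ bonds (C2–C3 and C1–C6) forming in the same step. C3 and C6 come out cis because the E,E geometry of 4 is transferred suprafacially; their absolute configuration follows from the catalyst-controlled dienophile face combined with the formyl-endo orientation, which also fixes C1 (formyl β, bromine α). The step needs both face selectivity and endo/exo selectivity, because the two diastereomers formed on one dienophile face are antipodal at C3/C6 and would give opposite enantiomers once C1 is flattened; the symmetrical diene removes any regiochemical question, and the Lewis-acid-bound formyl group should favour the endo mode with an acyclic diene. The quaternary C1 carries no hydrogen, so neither acetate can be lost by E1cB from the adduct.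

Step 3
Reactants: 5 (1R,2R,5R)-2,5-diacetoxy-1-bromocyclohex-3-ene-1-carbaldehyde
Product: 6 (1R,2R,3S,4R,5R)-2,5-diacetoxy-1-bromo-3,4-dihydroxycyclohexane-1-carbaldehyde (4α,5α-diol, 3β,6β-diacetate, 1β-formyl, 1α-bromo in target numbering)
Conditions: OsO4 (2 mol %), NMO, citric acid, t-BuOH–H2O (1:1), rt
Reagents that add atoms: OsO4, O=[Os](=O)(=O)=O (catalytic oxygen carrier); N-methylmorpholine N-oxide, C[N+]1([O-])CCOCC1; water, O
Why: Catalytic osmylation (Upjohn dihydroxylation) should add both oxygens suprafacially to C4=C5 from the face opposite the two allylic acetoxy groups, as in the hydroxylation of related diacetoxycyclohexene cycloadducts, which sets C4 and C5 (α) relative to C3 and C6; the citric acid buffer speeds turnover on this electron-poor alkene and suppresses acetyl migration, and the trans-disposed formyl group cannot form a lactol with the new hydroxyls.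

Step 4
Reactants: 6 the 4α,5α-diol; 7 trimethyl orthobenzoate
Product: 8 cyclic methyl orthobenzoate of 6 (O4 and O5 bridged by C(OMe)Ph as a cis-fused 2-methoxy-2-phenyl-1,3-dioxolane; mixture of epimers at the orthoester carbon)
Conditions: PhC(OMe)3, PPTS (cat.), CH2Cl2, rt; then Et3N
Reagents that add atoms: trimethyl orthobenzoate 7, COC(OC)(OC)c1ccccc1
Why: Acid-catalysed orthoester exchange closes a five-membered dioxolane on the only cis-diol, the new orthoester carbon arises as an inconsequential mixture of epimers that converge in step 8, and the fully substituted α-bromo aldehyde is too hindered and too electron-poor to be acetalised under these mild conditions.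

Step 5
Reactants: 8 the bromo aldehyde orthoester
Product: 9 enal orthoester (C1=C2 alkene conjugated with the C7 formyl group; 3β,6β-diacetate; 4α,5α-orthobenzoate)
Conditions: DBU, toluene, 0 → 40 °C
Reagents that add atoms: none
Why: E2 dehydrobromination: with bromine axial on the α face only the axial β-hydrogen on C2 is antiperiplanar, whereas H6 is cis to bromine and cannot react, so the conjugated C1=C2 enal should form without touching oxygenated C6 and the C1 stereocentre is erased; the orthoester and acetates are stable to the non-nucleophilic base.

Step 6
Reactants: 9 the enal orthoester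
Product: 10 allylic alcohol orthoester (C7H2OH on C1; otherwise as 9)
Conditions: NaBH4, CeCl3·7H2O, MeOH, −78 °C; AcOH quench
Reagents that add atoms: none
Why: Luche reduction delivers hydride to the aldehyde carbon (1,2-addition) and not to C2, the esters and the orthoester are inert at this temperature, and no stereocentre is made or touched; the cold acidic quench prevents O6 to O7 acetyl migration.

Step 7
Reactants: 10 the allylic alcohol orthoester; 11 benzoyl chloride
Product: 12 C7 benzoate orthoester (C7H2OBz; 3β,6β-diacetate; 4α,5α-orthobenzoate)
Conditions: BzCl, Et3N, DMAP (cat.), CH2Cl2, 0 °C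
Reagents that add atoms: benzoyl chloride 11, O=C(Cl)c1ccccc1
Why: DMAP-catalysed acylation of the only free hydroxyl, a primary allylic alcohol, under basic conditions that leave the acid-labile orthoester intact.

Step 8
Reactants: 12 the C7 benzoate orthoester
Product: 14 [(3R,4S,5R,6S)-5-(benzoyloxy)-3,4,6-trihydroxycyclohex-1-en-1-yl]methyl benzoate, via 3,6-di-O-acetyl 5-O-benzoate 13 (not isolated)
Conditions: AcOH–H2O (4:1), rt; concentrate; then HCl (1.25 M in MeOH), 0 °C → rt
Reagents that add atoms: water, O
Why: Aqueous acid ionises the orthoester to the 2-phenyl-1,3-dioxolan-2-ylium ion, water adds, and the hemi-orthoester should collapse with the acyl group staying on the axial oxygen (the usual outcome for cyclic orthoesters of cis-diols on six-membered rings), which is O5 because A(1,2) strain between C7 and the C6 acetate holds O6 pseudoaxial and hence O5 axial and O4 equatorial; acid-catalysed methanolysis then removes the two acetates much faster than the conjugated benzoates, without touching any stereocentre.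

Compound list
1 | acrolein (prop-2-enal) | C=CC=O | starting material
2 | 2,3-dibromopropanal (racemic) | O=CC(Br)CBr | intermediate
3 | 2-bromoacrolein (2-bromoprop-2-enal) | C=C(Br)C=O | intermediate
4 | (1E,3E)-buta-1,3-diene-1,4-diyl diacetate | CC(=O)O/C=C/C=C/OC(C)=O | starting material
5 | (1R,2R,5R)-2,5-diacetoxy-1-bromocyclohex-3-ene-1-carbaldehyde (formyl cis to both acetoxy groups) | O=C[C@@]1(Br)C[C@@H](OC(C)=O)C=C[C@H]1OC(C)=O | intermediate
6 | (1R,2R,3S,4R,5R)-2,5-diacetoxy-1-bromo-3,4-dihydroxycyclohexane-1-carbaldehyde (diol trans to the flanking acetates) | O=C[C@@]1(Br)C[C@@H](OC(C)=O)[C@H](O)[C@H](O)[C@H]1OC(C)=O | intermediate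
7 | trimethyl orthobenzoate | COC(OC)(OC)c1ccccc1 | starting material
8 | 4,5-O-(α-methoxybenzylidene) orthoester of 6 (epimers at the orthoester carbon) | O=C[C@@]1(Br)C[C@@H](OC(C)=O)[C@@H]2OC(OC)(c3ccccc3)O[C@@H]2[C@H]1OC(C)=O | intermediate
9 | 3β,6β-diacetoxy-4α,5α-O-(α-methoxybenzylidene)cyclohex-1-ene-1-carbaldehyde (target numbering) | O=CC1=C[C@@H](OC(C)=O)[C@@H]2OC(OC)(c3ccccc3)O[C@@H]2[C@H]1OC(C)=O | intermediate
10 | corresponding allylic alcohol (C7H2OH) | OCC1=C[C@@H](OC(C)=O)[C@@H]2OC(OC)(c3ccccc3)O[C@@H]2[C@H]1OC(C)=O | intermediate
11 | benzoyl chloride | O=C(Cl)c1ccccc1 | starting material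
12 | C7 benzoate of 10 | O=C(OCC1=C[C@@H](OC(C)=O)[C@@H]2OC(OC)(c3ccccc3)O[C@@H]2[C@H]1OC(C)=O)c1ccccc1 | intermediate
13 | [3β,6β-diacetoxy-5α-(benzoyloxy)-4α-hydroxycyclohex-1-en-1-yl]methyl benzoate | O=C(OCC1=C[C@@H](OC(C)=O)[C@H](O)[C@H](OC(=O)c2ccccc2)[C@H]1OC(C)=O)c1ccccc1 | intermediate
14 | [(3R,4S,5R,6S)-5-(benzoyloxy)-3,4,6-trihydroxycyclohex-1-en-1-yl]methyl benzoate (CNP0198957.1) | O=C(OCC1=C[C@@H](O)[C@H](O)[C@H](OC(=O)c2ccccc2)[C@H]1O)c1ccccc1 | target

Total step count: 8. Longest linear sequence: 8 steps (1 to 14); 7 steps from the purchased diene 4.

Steps most likely to fail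

Step 2. The electron-poor, acid-sensitive diene may react too slowly with the catalyst-bound dienophile or decompose, and face selectivity or endo/exo selectivity may be eroded; either erosion lowers the enantiomeric purity of everything downstream. Fallback: setting out from 3 and 4, the cycloaddition is run thermally without a catalyst (toluene, BHT, 70 °C), the usual way this diene is engaged by acrylic dienophiles, giving after removal of the exo epimer the racemic formyl-endo adduct F1. Its enantiomers are separated by preparative chromatography on a cellulose tris(3,5-dimethylphenylcarbamate) stationary phase, and the (1R,2R,5R) enantiomer re-enters the route as 5.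

Step 5. The anti elimination may be slow, because bromine must turn axial against a syn-axial oxygen. The enal once formed may also suffer γ-deprotonation and vinylogous loss of the C6 acetate, leading towards aromatisation. Fallback: setting out from 8, the carbonyl group is removed before the elimination. NaBH4 (MeOH, −40 °C, AcOH quench) gives the bromohydrin F2, and benzoylation (BzCl, Et3N, DMAP, 0 °C) gives the tertiary bromo benzoate F3. E2 elimination with DBU in hot toluene, where no acidifying carbonyl remains and H6 is still syn to bromine, should then give mainly the endocyclic alkene, rejoining the route at 12.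

Step 8. Orthoester opening may deliver the benzoyl group to O4 instead of O5 if the ring reacts through the other half-chair, and benzoyl migration across the cis-diol or partial benzoate methanolysis may occur while the acetates are removed. Fallback: setting out from 12, PPTS in dry MeOH exchanges the orthoester for the free 4,5-diol F4 with the acetates retained. Borinate-catalysed benzoylation (2-aminoethyl diphenylborinate cat., BzCl, i-Pr2NEt, MeCN) acylates the equatorial oxygen of a cis-diol, the opposite positional preference to orthoester opening. In the case this fallback answers, that oxygen is O5, so the product is 13, where the route is rejoined before the acetate methanolysis.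

Further compounds
F1 | step 2 | racemic 2,5-diacetoxy-1-bromocyclohex-3-ene-1-carbaldehyde, formyl cis to both acetoxy groups (both enantiomers) | O=C[C@@]1(Br)C[C@@H](OC(C)=O)C=C[C@H]1OC(C)=O.O=C[C@]1(Br)C[C@H](OC(C)=O)C=C[C@@H]1OC(C)=O
F2 | step 5 | bromohydrin: 8 with the formyl group reduced to CH2OH | OC[C@@]1(Br)C[C@@H](OC(C)=O)[C@@H]2OC(OC)(c3ccccc3)O[C@@H]2[C@H]1OC(C)=O
F3 | step 5 | C7 benzoate of F2 (tertiary bromide) | O=C(OC[C@@]1(Br)C[C@@H](OC(C)=O)[C@@H]2OC(OC)(c3ccccc3)O[C@@H]2[C@H]1OC(C)=O)c1ccccc1
F4 | step 8 | (3β,6β-diacetoxy-4α,5α-dihydroxycyclohex-1-en-1-yl)methyl benzoate | O=C(OCC1=C[C@@H](OC(C)=O)[C@H](O)[C@H](O)[C@H]1OC(C)=O)c1ccccc1
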